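**Retrosynthetic overview** (C1 = CO2H carbon, C2–C5 ring carbons, C6–C17 hexaene, C18/C19 dione, C20–C24 side chain)
1. C11–C12: Stille coupling of an iodotriene acid (C1–C11) with a trienylstannane dione (C12–C24).
2. C12–C24 arm: two Wittig olefinations (C20=C21, then C16=C17) on the bis-ylide of 1,4-dibromobutane-2,3-dione, using (R)-2-methylbutanal and a stannyl dienal from (E)-pent-2-en-4-yn-1-ol.
3. C1–C11 arm: primary alcohol to acid, Takai iodo-olefination (C10=C11) and cross-metathesis with sorbaldehyde (C6=C7) on a 5-vinyl-2-(hydroxymethyl)oxolan-3-ol.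
4. The only ring (the oxolane) is closed in step 4 by a cobalt/O2 radical oxidative cyclisation of the unprotected, C2-symmetric (3R,5R)-hepta-1,6-diene-3,5-diol; it forms O1–C2 and C1–OH and sets C2.
5. The diol comes from penta-1,4-diene by double epoxidation, hydrolytic kinetic resolution and sulfonium-ylide homologation.

Assumption: (R)-2-methylbutan-1-ol and geometrically pure (E)-pent-2-en-4-yn-1-ol are bought as single isomers.

**Route**

Step 1
Reactants: 1 penta-1,4-diene
Product: 2 2,2′-methylenebis(oxirane) (1,2:4,5-diepoxypentane; mixture of the racemate and the meso form)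
Conditions: mCPBA (2.3 equiv), CH2Cl2, 0 °C → rt
Reagents that add atoms: meta-chloroperoxybenzoic acid, OOC(=O)c1cccc(Cl)c1
Why: Prilezhaev epoxidation of both isolated terminal alkenes; no stereocontrol is needed here because step 2 selects the wanted isomer.

Step 2
Reactants: 2 2,2′-methylenebis(oxirane) (isomer mixture)
Product: 3 (2R,2′R)-2,2′-methylenebis(oxirane)
Conditions: (R,R)-Co(salen)(OAc) (1 mol %; salen = N,N′-bis(3,5-di-tert-butylsalicylidene)cyclohexane-1,2-diamine dianion, trivalent cobalt), H2O (1.0 equiv), THF, 0 °C → rt; distillation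
Reagents that add atoms: none
Why: Jacobsen hydrolytic kinetic resolution, in which the catalyst hydrolyses (S)-configured terminal oxiranes so that only the bis-epoxide with two (R) rings distils (maximum 25 %, very high ee through double selection); this fixes the future C3 and C5.

Step 3
Reactants: 3 (2R,2′R)-2,2′-methylenebis(oxirane)
Product: 4 (3R,5R)-hepta-1,6-diene-3,5-diol
Conditions: Me3S+ I− (6 equiv), n-BuLi (5.8 equiv), THF, −10 °C → rt
Reagents that add atoms: trimethylsulfonium iodide, C[S+](C)C.[I-]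
Why: Alcaraz–Mioskowski one-carbon homologation, in which dimethylsulfonium methylide opens each oxirane at CH2 and the betaine eliminates Me2S to the allylic alcohol; the carbinol centres are not touched.

Step 4
Reactants: 4 (3R,5R)-hepta-1,6-diene-3,5-diol
Product: 6 (2S,3R,5R)-5-ethenyl-2-(hydroxymethyl)oxolan-3-ol, via hydroperoxide 5 (not isolated)
Conditions: Co(modp)2 (10 mol %; bis(1-morpholinocarbamoyl-4,4-dimethylpentane-1,3-dionato)cobalt, divalent cobalt), O2 (1 atm), t-BuOOH (10 mol %), i-PrOH, 55 °C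
Reagents that add atoms: dioxygen, O=O
Why: Mukaiyama aerobic oxidative cyclisation, a cobalt/O2 radical process in which the cobalt-bound alkoxide closes 5-exo onto the distal vinyl group and the resulting oxolanylmethyl radical is trapped by O2 and reduced to the alcohol; the 1-vinyl substituent directs 2,5-trans and the 3-hydroxyl directs 2,3-trans (both reinforcing, setting C2), and C2 symmetry makes the two hydroxyls equivalent so either one gives the same product.

Step 5
Reactants: 6 (2S,3R,5R)-5-ethenyl-2-(hydroxymethyl)oxolan-3-ol; 7 (2E,4E)-hexa-2,4-dienal (sorbaldehyde)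
Product: 8 (2E,4E)-5-[(2R,4R,5S)-4-hydroxy-5-(hydroxymethyl)oxolan-2-yl]penta-2,4-dienal
Conditions: 7 (4 equiv), second-generation Hoveyda–Grubbs catalyst RuCl2(H2IMes)(=CH–C6H4-2-OiPr) (5 mol %), CH2Cl2, 40 °C
Reagents that add atoms: none
Why: Chemoselective olefin cross-metathesis at the electron-richer distal (propenyl) alkene of the electron-poor diene, by analogy with cross-metathesis of sorbate esters; propene is lost and the new C6=C7 bond is E under thermodynamic control, with free hydroxyls tolerated.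

Step 6
Reactants: 8 (2E,4E)-5-[(2R,4R,5S)-4-hydroxy-5-(hydroxymethyl)oxolan-2-yl]penta-2,4-dienal
Product: 9 (2S,3R,5R)-2-(hydroxymethyl)-5-[(1E,3E,5E)-6-iodohexa-1,3,5-trien-1-yl]oxolan-3-ol
Conditions: CHI3 (2.5 equiv), CrCl2 (10 equiv), THF/1,4-dioxane (1:6), 0 °C → rt, dark
Reagents that add atoms: iodoform, IC(I)I
Why: Takai iodo-olefination through the gem-dichromium carbenoid, E-selective for conjugated aldehydes and tolerant of free hydroxyls; it adds C11 with its iodine.

Step 7
Reactants: 9 (2S,3R,5R)-2-(hydroxymethyl)-5-[(1E,3E,5E)-6-iodohexa-1,3,5-trien-1-yl]oxolan-3-ol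
Product: 11 (2R,3R,5R)-3-hydroxy-5-[(1E,3E,5E)-6-iodohexa-1,3,5-trien-1-yl]oxolane-2-carboxylic acid, via aldehyde 10 (not isolated)
Conditions: TEMPO (20 mol %), PhI(OAc)2 (2.5 equiv), MeCN/H2O (1:1), 0 °C → rt, dark
Reagents that add atoms: water, O
Why: Epp–Widlanski TEMPO/PhI(OAc)2 oxidation, selective for the primary alcohol and carried through the aldehyde hydrate to the acid (as in uronic acid synthesis); the secondary hydroxyl is untouched and the transient aldehyde already has the more stable trans,trans arrangement.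

Step 8
Reactants: 12 1,4-dibromobutane-2,3-dione
Product: 14 1,4-bis(triphenyl-λ5-phosphanylidene)butane-2,3-dione, via bisphosphonium dibromide 13 (not isolated)
Conditions: PPh3 (2.1 equiv), CH2Cl2, rt; then aq Na2CO3, rt
Reagents that add atoms: triphenylphosphine, c1ccc(cc1)P(c1ccccc1)c1ccccc1
Why: Double SN2 displacement of the α-bromo ketone by PPh3 followed by deprotonation gives the acyl-stabilised bis-ylide (same reaction type as the ylide from ethyl bromopyruvate).

Step 9
Reactants: 15 (R)-2-methylbutan-1-ol; 14 1,4-bis(triphenyl-λ5-phosphanylidene)butane-2,3-dione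
Product: 17 (4E,6R)-6-methyl-1-(triphenyl-λ5-phosphanylidene)oct-4-ene-2,3-dione, via (R)-2-methylbutanal 16 (not isolated)
Conditions: 15, TEMPO (10 mol %), PhI(OAc)2 (1.1 equiv), CH2Cl2, rt; then added to 14 (3 equiv), CH2Cl2, rt; aq NaHCO3 wash, excess 14 recovered
Reagents that add atoms: none
Why: One-pot TEMPO/PhI(OAc)2 oxidation–Wittig olefination, in which the labile α-branched aldehyde is never isolated or exposed to strong base (C22 is kept) and the stabilised ylide gives the E-enone; the threefold excess of bis-ylide holds the reaction at mono-olefination.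

Step 10
Reactants: 18 (E)-pent-2-en-4-yn-1-ol
Product: 19 (2E,4E)-5-(tributylstannyl)penta-2,4-dien-1-ol
Conditions: Bu3SnH (1.2 equiv), PdCl2(PPh3)2 (2 mol %), THF, 0 °C
Reagents that add atoms: tributyltin hydride, CCCC[SnH](CCCC)CCCC
Why: Palladium-catalysed syn-hydrostannation of the terminal alkyne of a conjugated enyne places tin on the terminal carbon and gives the E-alkene (C12=C13).

Step 11
Reactants: 19 (2E,4E)-5-(tributylstannyl)penta-2,4-dien-1-ol; 17 (4E,6R)-6-methyl-1-(triphenyl-λ5-phosphanylidene)oct-4-ene-2,3-dione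
Product: 21 (1E,3E,5E,9E,11R)-11-methyl-1-(tributylstannyl)trideca-1,3,5,9-tetraene-7,8-dione, via stannyl dienal 20 (not isolated)
Conditions: activated MnO2 (15 equiv), 17 (1.2 equiv), CH2Cl2, rt → 40 °C, dark
Reagents that add atoms: none
Why: Taylor tandem oxidation–Wittig process, in which MnO2 oxidises the dienylic alcohol and the stabilised ylide traps the dienal at once to form the E C16=C17 bond under neutral conditions that leave the C–Sn bond, the dione and C22 alone.

Step 12
Reactants: 11 (2R,3R,5R)-3-hydroxy-5-[(1E,3E,5E)-6-iodohexa-1,3,5-trien-1-yl]oxolane-2-carboxylic acid; 21 (1E,3E,5E,9E,11R)-11-methyl-1-(tributylstannyl)trideca-1,3,5,9-tetraene-7,8-dione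
Product: 22 (2R,3R,5R)-3-hydroxy-5-[(1E,3E,5E,7E,9E,11E,15E,17R)-17-methyl-13,14-dioxononadeca-1,3,5,7,9,11,15-heptaen-1-yl]oxolane-2-carboxylic acid (target)
Conditions: Pd2(dba)3 (5 mol %), AsPh3 (40 mol %), i-Pr2NEt (1.1 equiv), DMF/THF (1:1), rt, dark, argon
Reagents that add atoms: none
Why: Stille coupling under Farina conditions joins C11–C12 with retention of both alkene geometries in a neutral medium that tolerates the free acid, the hydroxyl and the ene-dione, and no stereocentre is involved.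

**Compound list**
1 | penta-1,4-diene | C=CCC=C | starting material
2 | 2,2′-methylenebis(oxirane), racemate plus meso form | C1OC1CC1CO1 | intermediate
3 | (2R,2′R)-2,2′-methylenebis(oxirane) | C1[C@H](O1)C[C@@H]1CO1 | intermediate
4 | (3R,5R)-hepta-1,6-diene-3,5-diol | C=C[C@H](O)C[C@@H](O)C=C | intermediate
5 | (2S,3R,5R)-5-ethenyl-2-(hydroperoxymethyl)oxolan-3-ol | C=C[C@H]1C[C@@H](O)[C@H](COO)O1 | intermediate
6 | (2S,3R,5R)-5-ethenyl-2-(hydroxymethyl)oxolan-3-ol | C=C[C@H]1C[C@@H](O)[C@H](CO)O1 | intermediate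
7 | (2E,4E)-hexa-2,4-dienal | C/C=C/C=C/C=O | starting material
8 | (2E,4E)-5-[(2R,4R,5S)-4-hydroxy-5-(hydroxymethyl)oxolan-2-yl]penta-2,4-dienal | O=C/C=C/C=C/[C@H]1C[C@@H](O)[C@H](CO)O1 | intermediate
9 | (2S,3R,5R)-2-(hydroxymethyl)-5-[(1E,3E,5E)-6-iodohexa-1,3,5-trien-1-yl]oxolan-3-ol | I/C=C/C=C/C=C/[C@H]1C[C@@H](O)[C@H](CO)O1 | intermediate
10 | (2R,3R,5R)-3-hydroxy-5-[(1E,3E,5E)-6-iodohexa-1,3,5-trien-1-yl]oxolane-2-carbaldehyde | I/C=C/C=C/C=C/[C@H]1C[C@@H](O)[C@H](C=O)O1 | intermediate
11 | (2R,3R,5R)-3-hydroxy-5-[(1E,3E,5E)-6-iodohexa-1,3,5-trien-1-yl]oxolane-2-carboxylic acid | I/C=C/C=C/C=C/[C@H]1C[C@@H](O)[C@H](C(=O)O)O1 | intermediate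
12 | 1,4-dibromobutane-2,3-dione | O=C(CBr)C(=O)CBr | starting material
13 | (2,3-dioxobutane-1,4-diyl)bis(triphenylphosphonium) dibromide | O=C(C[P+](c1ccccc1)(c1ccccc1)c1ccccc1)C(=O)C[P+](c1ccccc1)(c1ccccc1)c1ccccc1.[Br-].[Br-] | intermediate
14 | 1,4-bis(triphenyl-λ5-phosphanylidene)butane-2,3-dione | O=C(C=P(c1ccccc1)(c1ccccc1)c1ccccc1)C(=O)C=P(c1ccccc1)(c1ccccc1)c1ccccc1 | intermediate
15 | (R)-2-methylbutan-1-ol | CC[C@@H](C)CO | starting material
16 | (R)-2-methylbutanal | CC[C@@H](C)C=O | intermediate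
17 | (4E,6R)-6-methyl-1-(triphenyl-λ5-phosphanylidene)oct-4-ene-2,3-dione | CC[C@@H](C)/C=C/C(=O)C(=O)C=P(c1ccccc1)(c1ccccc1)c1ccccc1 | intermediate
18 | (E)-pent-2-en-4-yn-1-ol | OC/C=C/C#C | starting material
19 | (2E,4E)-5-(tributylstannyl)penta-2,4-dien-1-ol | OC/C=C/C=C/[Sn](CCCC)(CCCC)CCCC | intermediate
20 | (2E,4E)-5-(tributylstannyl)penta-2,4-dienal | O=C/C=C/C=C/[Sn](CCCC)(CCCC)CCCC | intermediate
21 | (1E,3E,5E,9E,11R)-11-methyl-1-(tributylstannyl)trideca-1,3,5,9-tetraene-7,8-dione | CC[C@@H](C)/C=C/C(=O)C(=O)/C=C/C=C/C=C/[Sn](CCCC)(CCCC)CCCC | intermediate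
22 | (2R,3R,5R)-3-hydroxy-5-[(1E,3E,5E,7E,9E,11E,15E,17R)-17-methyl-13,14-dioxononadeca-1,3,5,7,9,11,15-heptaen-1-yl]oxolane-2-carboxylic acid | CC[C@@H](C)/C=C/C(=O)C(=O)/C=C/C=C/C=C/C=C/C=C/C=C/[C@H]1C[C@@H](O)[C@H](C(=O)O)O1 | target

**Totals**
Total step count: 12. Longest linear sequence: 8 (steps 1–7, then 12).

**The three steps most likely to fail**

Step 4. The unprotected bis-allylic 1,3-diol may chelate cobalt, the hydroxylated alkene is a poorer donor than the usual substrates, and allylic alcohol oxidation can compete. The fallback sets out from 4 and comes back at 6, and it closes the ring by an ionic epoxide opening instead. Sharpless epoxidation of one vinyl carbinol (Ti(OiPr)4, D-(−)-DIPT, t-BuOOH 1.0 equiv, CH2Cl2, −20 °C; matched for the (R)-carbinols, unreacted 4 recycled) gives the erythro epoxy diol (1R,3R)-1-[(2S)-oxiran-2-yl]pent-4-ene-1,3-diol F1. Catalytic camphorsulfonic acid in CH2Cl2 then lets the distal hydroxyl open the oxirane 5-exo with inversion to the all-cis oxolane (2R,3R,5R)-5-ethenyl-2-(hydroxymethyl)oxolan-3-ol F2, the C2 epimer of 6. TEMPO/PhI(OAc)2 in dry CH2Cl2 gives the all-cis aldehyde (2S,3R,5R)-5-ethenyl-3-hydroxyoxolane-2-carbaldehyde F3. Et3N equilibrates its α-alkoxy centre to the more stable trans,trans aldehyde (2R,3R,5R)-5-ethenyl-3-hydroxyoxolane-2-carbaldehyde F4, and NaBH4 (MeOH, 0 °C) returns 6.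

Step 5. Cross-metathesis with a dienal is less secure than with a simple enal, because the ruthenium vinylcarbene can be sluggish and the other alkene of sorbaldehyde can react. The fallback sets out from 6 and comes back at 8, building the dienal in two increments. Cross-metathesis of 6 with crotonaldehyde (same ruthenium catalyst, CH2Cl2, 40 °C) gives the enal (2E)-3-[(2R,4R,5S)-4-hydroxy-5-(hydroxymethyl)oxolan-2-yl]prop-2-enal F5. A two-carbon Wittig homologation with (triphenylphosphoranylidene)acetaldehyde (1.1 equiv, toluene, 60 °C) then gives 8.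

Step 12. The stannane 21 is conjugated to the dione and transmetalates slowly, while the hexaene ene-dione product is sensitive to light and to long reaction times. The fallback sets out from 11 and 19 and comes back at 22, and it makes the C16=C17 bond last by a neutral Wittig reaction. Compound 19 is oxidised with MnO2 and the dienal 20 is isolated. Stille coupling of 11 with 20 (Pd2(dba)3, AsPh3, DMF, rt, dark) gives the pentaenal acid (2R,3R,5R)-3-hydroxy-5-[(1E,3E,5E,7E,9E)-11-oxoundeca-1,3,5,7,9-pentaen-1-yl]oxolane-2-carboxylic acid F6. Wittig olefination of F6 with ylide 17 (2.5 equiv, toluene, 50 °C, dark; the first equivalent is consumed by the acid and regenerated on work-up) gives 22.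

**Further compounds**
F1 | step 4 | (1R,3R)-1-[(2S)-oxiran-2-yl]pent-4-ene-1,3-diol | C=C[C@H](O)C[C@@H](O)[C@@H]1CO1
F2 | step 4 | (2R,3R,5R)-5-ethenyl-2-(hydroxymethyl)oxolan-3-ol | C=C[C@H]1C[C@@H](O)[C@@H](CO)O1
F3 | step 4 | (2S,3R,5R)-5-ethenyl-3-hydroxyoxolane-2-carbaldehyde | C=C[C@H]1C[C@@H](O)[C@@H](C=O)O1
F4 | step 4 | (2R,3R,5R)-5-ethenyl-3-hydroxyoxolane-2-carbaldehyde | C=C[C@H]1C[C@@H](O)[C@H](C=O)O1
F5 | step 5 | (2E)-3-[(2R,4R,5S)-4-hydroxy-5-(hydroxymethyl)oxolan-2-yl]prop-2-enal | O=C/C=C/[C@H]1C[C@@H](O)[C@H](CO)O1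
F6 | step 12 | (2R,3R,5R)-3-hydroxy-5-[(1E,3E,5E,7E,9E)-11-oxoundeca-1,3,5,7,9-pentaen-1-yl]oxolane-2-carboxylic acid | O=C/C=C/C=C/C=C/C=C/C=C/[C@H]1C[C@@H](O)[C@H](C(=O)O)O1
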